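## Retrosynthetic overview
1. Target ⇒ kinetic 1,4-addition of BrCl (Br to C1, Cl to C4) across the s-trans diene of a 6-bromo-4-chloro-5,5-dimethyl-1-vinylcyclohexene. This sets C4 and the Z-ethylidene.
2. Vinylcyclohexene ⇒ the only ring closure, the C7–C10 bond. A (Z)-bromodiene attacks an enantiopure chloriranium ion 6-endo, as in ochtodane biogenesis from a halogenated myrcene. C6–Cl and C10–Br are set together.
3. Chloriranium ion ⇒ (R)-6,7-epoxide of (Z)-10-bromomyrcene, by HCl opening, O-triflation and 1,2-chlorine participation (inversion at C6) in one flask.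
4. Epoxide ⇒ Shi epoxidation of (Z)-10-bromomyrcene. That diene ⇒ homoprenyl bromide + but-3-yn-2-ol (anti-carbomagnesiation/bromination, then dehydration).
5. Ring order: one carbocycle only, formed in step 4.

Assumption: operations run in one flask without work-up count as one step, and positions use myrcene numbering, C1=C2–C3(=C10)–C4–C5–C6=C7(CH3)2.

## Route

**Step 1**
Reactants: 1 5-bromo-2-methylpent-2-ene (homoprenyl bromide); 2 but-3-yn-2-ol (racemic)
Product: 5 (3Z)-3-(bromomethylidene)-7-methyloct-6-en-2-ol (racemic carbinol), via homoprenylmagnesium bromide 3 (not isolated), via oxamagnesole chelate 4 (not isolated)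
Conditions: 1 (1.6 equiv), Mg, THF, 40 °C; 2 + MeMgBr (1.0 equiv), THF, 0 °C; combine, CuI (15 mol %), 0 °C → rt; NBS, THF, −78 → −20 °C; H2O/aq NH4Cl
Reagents that add atoms: N-bromosuccinimide, O=C1CCC(=O)N1Br
Why: Copper-catalysed, alkoxide-directed anti-carbomagnesiation of a propargylic alcohol puts the alkyl group on the alkyne carbon next to the carbinol and the magnesium on the terminal carbon inside a five-membered O–Mg chelate (cis to the carbinol carbon), and C–Mg to C–Br exchange with NBS goes with retention, so bromine is locked cis to the future vinyl group (Z).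

**Step 2**
Reactants: 5 (3Z)-3-(bromomethylidene)-7-methyloct-6-en-2-ol
Product: 6 (3Z)-3-(bromomethylidene)-7-methylocta-1,6-diene [(Z)-10-bromomyrcene]
Conditions: Burgess reagent (1.5 equiv), PhMe, 50 °C
Reagents that add atoms: none
Why: In the Burgess dehydration the syn (Ei) elimination of the sulfamate ester can only take a hydrogen of the methyl group (the other β-carbon is sp2 and carries no hydrogen), so the vinyl group forms without free ionisation, the Z-vinyl bromide is untouched and the racemic carbinol centre is erased.

**Step 3**
Reactants: 6 (Z)-10-bromomyrcene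
Product: 7 (3R)-3-[(3Z)-3-(bromomethylidene)pent-4-en-1-yl]-2,2-dimethyloxirane
Conditions: D-fructose-derived Shi ketone (30 mol %), KHSO5 (as Oxone, 1.4 equiv), K2CO3, Bu4NHSO4 (cat.), MeCN–CH2(OMe)2/aq borate–EDTA buffer pH 10.5, 0 °C
Reagents that add atoms: potassium peroxymonosulfate, [K+].[O-]S(=O)(=O)OO
Why: In the Shi epoxidation the electrophilic chiral dioxirane takes the only electron-rich trisubstituted alkene (the bromodiene is deactivated), and the spiro transition state of the D-fructose-derived ketone delivers oxygen to the face that gives R at C6 (about 90–95% ee expected for a prenyl terminus).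

**Step 4 (key step)**
Reactants: 7 (3R)-3-[(3Z)-3-(bromomethylidene)pent-4-en-1-yl]-2,2-dimethyloxirane
Product: 12 (4S,6R)-6-bromo-4-chloro-1-ethenyl-5,5-dimethylcyclohex-1-ene, via chlorohydrin 8 (not isolated), via chlorohydrin triflate 9 (not isolated), via chloriranium ion 10 (not isolated), via cyclised allyl cation 11 (not isolated)
Conditions: HCl (1.0 equiv, 2 M in Et2O), CH2Cl2, −78 °C; then 2,6-di-tert-butyl-4-methylpyridine (DTBMP, 3 equiv), Tf2O (1.1 equiv), −78 °C; then EtNO2, −78 → −20 °C; aq NaHCO3
Reagents that add atoms: hydrogen chloride, Cl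
Why: Proposed new method: HCl opens the epoxide at the tertiary carbon and leaves the C6–O bond intact, triflation turns C6–O into a nucleofuge that the vicinal chlorine expels from the rear (anchimeric assistance, inversion at C6, and the regiochemistry of the opening is immaterial because both C–O bonds are replaced through the same ion), the configurationally stable chloriranium ion 10 is then opened at its tertiary carbon by C10 of the bromodiene through a chair in which C6–Cl is equatorial (anti to the forming bond) and the bromine, trans to C4 on the Z-alkene, also becomes equatorial, so 6S and the cis C10–Br centre are set in one event, and the hindered pyridine removes the axial C4–H of the tertiary allyl cation 11 to give the conjugated diene; the closest known reaction types are the enantiospecific solvolysis of β-halo sulfonates through haliranium ions and the haliranium-induced polyene cyclisation.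

**Step 5**
Reactants: 12 (4S,6R)-6-bromo-4-chloro-1-ethenyl-5,5-dimethylcyclohex-1-ene
Product: 14 (2S,3Z,4S,6S)-2-bromo-3-(2-bromoethylidene)-4,6-dichloro-1,1-dimethylcyclohexane (target), via bromoallyl cation 13 (not isolated)
Conditions: NBS (1.0 equiv) + HCl (1.0 equiv, 2 M in Et2O), CH2Cl2, 0 °C, 5 min (gives BrCl); cool to −78 °C, add to 12 in CH2Cl2–EtNO2, −78 °C, 10 min; cold aq Na2S2O3/NaHCO3; deactivated silica
Reagents that add atoms: N-bromosuccinimide, O=C1CCC(=O)N1Br; hydrogen chloride, Cl
Why: This is an electrophilic 1,4-addition of BrCl to a conjugated diene in which Br+ takes the unhindered terminal C1 (a cation at C3 would sit next to the C10–Br dipole), the planar s-trans diene (allylic bromine pseudoaxial to avoid A(1,2) strain with the vinyl group) places CH2Br cis to C10 in allyl cation 13, and chloride enters at the distal terminus C4 on the face opposite both ring halogens, which gives 4S and the Z-alkene under kinetic control.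

## Compound list
1 | 5-bromo-2-methylpent-2-ene | CC(C)=CCCBr | starting material
2 | but-3-yn-2-ol (racemic) | CC(O)C#C | starting material
3 | (4-methylpent-3-en-1-yl)magnesium bromide | CC(C)=CCC[Mg]Br | intermediate
4 | 5-methyl-4-(4-methylpent-3-en-1-yl)-2,5-dihydro-1,2-oxamagnesole | CC1O[Mg]C=C1CCC=C(C)C | intermediate
5 | (3Z)-3-(bromomethylidene)-7-methyloct-6-en-2-ol | CC(O)/C(CCC=C(C)C)=C\Br | intermediate
6 | (3Z)-3-(bromomethylidene)-7-methylocta-1,6-diene | C=C/C(CCC=C(C)C)=C\Br | intermediate
7 | (3R)-3-[(3Z)-3-(bromomethylidene)pent-4-en-1-yl]-2,2-dimethyloxirane | CC1(C)O[C@@H]1CC/C(C=C)=C/Br | intermediate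
8 | (3R,6Z)-6-(bromomethylidene)-2-chloro-2-methyloct-7-en-3-ol | CC(C)(Cl)[C@H](O)CC/C(C=C)=C/Br | intermediate
9 | (3R,6Z)-6-(bromomethylidene)-2-chloro-2-methyloct-7-en-3-yl trifluoromethanesulfonate | CC(C)(Cl)[C@H](OS(=O)(=O)C(F)(F)F)CC/C(C=C)=C/Br | intermediate
10 | (3S)-3-[(3Z)-3-(bromomethylidene)pent-4-en-1-yl]-2,2-dimethylchloriran-1-ium (triflate counter-ion) | CC1(C)[Cl+][C@H]1CC/C(C=C)=C/Br | intermediate
11 | 2-bromo-4-chloro-1-ethenyl-3,3-dimethylcyclohexan-1-ylium, Br and Cl cis (both equatorial), 4S (triflate counter-ion) | CC1(C)[C@H](Br)[C+](C=C)CC[C@@H]1Cl | intermediate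
12 | (4S,6R)-6-bromo-4-chloro-1-ethenyl-5,5-dimethylcyclohex-1-ene | CC1(C)[C@H](Br)C(C=C)=CC[C@@H]1Cl | intermediate
13 | 3-bromo-2-(2-bromoethylidene)-5-chloro-4,4-dimethylcyclohexan-1-ylium, CH2Br cis to CHBr (chloride counter-ion) | CC1(C)[C@H](Br)/C(=C\CBr)[CH+]C[C@@H]1Cl | intermediate
14 | (2S,3Z,4S,6S)-2-bromo-3-(2-bromoethylidene)-4,6-dichloro-1,1-dimethylcyclohexane | CC1(C)[C@H](Br)/C(=C\CBr)[C@@H](Cl)C[C@@H]1Cl | target

## Step count and risks
Total steps: 5. Longest linear sequence: 5.

**Step 4, highest risk.**
- The triflate 9 may ionise sluggishly.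
- Ion 10 may lose a methyl proton and give the acyclic allylic chloride, because the bromodiene is only a moderate π-nucleophile.
- Cation 11 may lose the C10 hydrogen instead of the C4 hydrogen.

The fallback sets out from 7 and comes back at 10. It generates the same ion by halide abstraction instead of sulfonate ionisation. Epoxide 7 is deoxydichlorinated with Ph3PCl2 in CH2Cl2 (both C–O bonds replaced, inversion at C6) to the isolable (3Z,6S)-3-(bromomethylidene)-6,7-dichloro-7-methyloct-1-ene F1. Its tertiary chloride is then abstracted with AgOTf (1.0 equiv) and DTBMP in CH2Cl2–EtNO2 at −78 °C. This gives 10 as its triflate, which cyclises to 12 as before. Exactly one equivalent of silver salt is used to spare the allylic bromide of 12.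

**Step 5.**
- Chloride may attack C2 and give the 1,2-adduct.
- Br+ may attack the ring alkene and give the Br/Cl-swapped isomer.
- The Z-alkene is probably the less stable geometric isomer: it places CH2Br next to the C10 bromine. Warming, Lewis acids or free halide could isomerise it.

The fallback sets out from 12 and comes back at 14. It removes the Br/Cl positional ambiguity by using a symmetrical dihalogen. Diene 12 is treated with Et4NCl3 in CH2Cl2–EtNO2 at −78 °C for 1,4-dichlorination, with the same s-trans geometry and the same facial arguments. The product is (2S,3Z,4S,6S)-2-bromo-4,6-dichloro-3-(2-chloroethylidene)-1,1-dimethylcyclohexane F2. Only its primary allylic chloride is exchanged with LiBr in acetone at 0 °C (Finkelstein SN2). The neopentyl C–Br and the secondary C–Cl are too hindered to react under these conditions.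

**Step 2.**
The allylic sulfamate may ionise or rearrange (SNi′). This would scramble the vinyl bromide geometry on which the C10 configuration depends.

The fallback sets out from 3 and comes back at 6. It builds the vinyl group by olefination instead of elimination.
- Grignard reagent 3 is added under CuI catalysis to prop-2-yn-1-ol that has been deprotonated with MeMgBr. This gives the chelate 4-(4-methylpent-3-en-1-yl)-2,5-dihydro-1,2-oxamagnesole F3.
- NBS converts F3 into (2Z)-2-(bromomethylidene)-6-methylhept-5-en-1-ol F4.
- MnO2 in CH2Cl2 oxidises F4 to (2Z)-2-(bromomethylidene)-6-methylhept-5-enal F5.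
- Wittig methylenation of F5 with Ph3P=CH2 in THF at −78 °C gives 6 with the geometry intact.

This costs one extra step.

## Further compounds
F1 | step 4 | (3Z,6S)-3-(bromomethylidene)-6,7-dichloro-7-methyloct-1-ene | CC(C)(Cl)[C@@H](Cl)CC/C(C=C)=C/Br
F2 | step 5 | (2S,3Z,4S,6S)-2-bromo-4,6-dichloro-3-(2-chloroethylidene)-1,1-dimethylcyclohexane | CC1(C)[C@H](Br)/C(=C\CCl)[C@@H](Cl)C[C@@H]1Cl
F3 | step 2 | 4-(4-methylpent-3-en-1-yl)-2,5-dihydro-1,2-oxamagnesole | C1O[Mg]C=C1CCC=C(C)C
F4 | step 2 | (2Z)-2-(bromomethylidene)-6-methylhept-5-en-1-ol | OC/C(CCC=C(C)C)=C\Br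
F5 | step 2 | (2Z)-2-(bromomethylidene)-6-methylhept-5-enal | O=C/C(CCC=C(C)C)=C\Br
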